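**Retrosynthetic overview**
1. Target 20 ⇐ 18: the C3 and C2 carbinols come from an α-ketol by equilibration and hydroxyl-directed reduction; 18 ⇐ 16: the eleven-membered ring and the C9 acetate come from a ring-closing Ni/Cr alkenylation that is terminated by O-acylation.
2. Key step (C–O bond): 15 ⇐ 13, an acid-triggered allylic oxygen transposition of a methyl carbinol/enol ether that forms the C2–O bond and the C1=C15 alkene from the vinylogous ester carried since quinone 2.
3. 13 ⇐ 10 + 11: the C1–C14 bond by B-alkyl Suzuki coupling with (S)-β-citronellene, which supplies C9–C14 and the C12 stereocentre.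
4. 8 ⇐ 4: the five-membered ring by ozonolysis/aldol ring contraction of the Diels–Alder cyclohexene, then convex-face hydrogenation (C7) and enol triflate formation.
5. 4 ⇐ 2 + 3: the six-membered ring, the C4 quaternary centre and C16 by chelation-controlled asymmetric Diels–Alder reaction; 2 ⇐ 1 by para-oxygenation of a phenol. Rings are formed in the order six, five, eleven.

Numbering note: the macrocycles are named with trinervitane numbering (C17 on C15, C18 on C4, C19 = CH2 on C8, C20 on C12), and the same carbon numbers are used for all intermediates in the "Why" lines.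

**Route**

Step 1
Reactants: 1 3-methoxy-5-methylphenol
Product: 2 2-methoxy-6-methylcyclohexa-2,5-diene-1,4-dione
Conditions: K2[ON(SO3)2] (Fremy's salt, 2.2 equiv), KH2PO4 buffer, H2O/acetone, 0–25 °C
Reagents that add atoms: Fremy's salt, [K+].[K+].[O]N(S(=O)(=O)[O-])S(=O)(=O)[O-]
Why: Teuber oxidation, in which the nitroxyl radical oxygenates the only free para position of the phenol (between OMe and Me), forming the C–O bond that becomes O3 and giving the p-quinone whose oxygens steer all later selectivity, with no stereocentre formed.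

Step 2
Reactants: 2 2-methoxy-6-methylcyclohexa-2,5-diene-1,4-dione, 3 2-methylbuta-1,3-diene (isoprene)
Product: 4 (4aR,8aS)-2-methoxy-6,8a-dimethyl-4a,5,8,8a-tetrahydronaphthalene-1,4-dione
Conditions: TiCl2(OiPr)2 (20 mol %), (R,R)-TADDOL (22 mol %), 4 Å MS, toluene/CH2Cl2, −78 → −30 °C
Reagents that add atoms: none
Why: Lewis-acid-promoted Diels–Alder reaction under chelation control, in which the chiral titanium TADDOLate binds the C3 carbonyl and the neighbouring methoxy oxygen of 2, activates only the methyl-bearing C=C, makes its CH terminus (C16) the electrophilic β-carbon so that the isoprene CH2 next to the methyl-bearing carbon bonds there, and shields one face, so that the C4 quaternary centre and C16 are set together cis (suprafacial) with the absolute sense fixed by the choice of ligand enantiomer.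

Step 3
Reactants: 4 (4aR,8aS)-2-methoxy-6,8a-dimethyl-4a,5,8,8a-tetrahydronaphthalene-1,4-dione
Product: 6 (3aS,7aS)-3-acetyl-6-methoxy-7a-methyl-3a,7a-dihydro-1H-indene-4,7-dione, via keto-aldehyde 5 (not isolated)
Conditions: O3, CH2Cl2, −78 °C (Sudan Red 7B end point); PPh3; then TsOH·H2O (10 mol %), 40 °C
Reagents that add atoms: ozone, [O-][O+]=O
Why: Ozonolysis cleaves the electron-rich trisubstituted ring alkene much faster than the acceptor-substituted methoxy-enedione C=C, and under acid the ketone enol carbon C7 of 5 adds to the more electrophilic aldehyde C6 and dehydrates (intramolecular aldol condensation), contracting the cyclohexene to the acetylcyclopentene without touching C4 or C16.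

Step 4
Reactants: 6 (3aS,7aS)-3-acetyl-6-methoxy-7a-methyl-3a,7a-dihydro-1H-indene-4,7-dione
Product: 7 (3R,3aR,7aS)-3-acetyl-6-methoxy-7a-methyl-2,3,3a,7a-tetrahydro-1H-indene-4,7-dione
Conditions: H2 (1 atm), 5% Pd/C, EtOAc, 0 °C
Reagents that add atoms: none
Why: Heterogeneous catalytic hydrogenation adds H2 cis from the convex face of the cis-fused bicycle (the face of the angular H and methyl, away from the dione ring at allylic C16), which sets C7 with the acetyl group cis to C15, while the donor-substituted methoxy-enedione C=C is expected to react much more slowly.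

Step 5
Reactants: 7 (3R,3aR,7aS)-3-acetyl-6-methoxy-7a-methyl-2,3,3a,7a-tetrahydro-1H-indene-4,7-dione
Product: 8 1-[(1R,3aS,7aR)-5-methoxy-3a-methyl-4,7-dioxo-2,3,3a,4,7,7a-hexahydro-1H-inden-1-yl]ethenyl trifluoromethanesulfonate
Conditions: KN(SiMe3)2 (1.05 equiv), THF, −78 °C; PhNTf2, −78 → 0 °C; aq NH4Cl
Reagents that add atoms: N-phenylbis(trifluoromethanesulfonimide), O=S(=O)(N(c1ccccc1)S(=O)(=O)C(F)(F)F)C(F)(F)F
Why: Kinetic deprotonation of the methyl ketone at the unhindered CH3 followed by O-sulfonylation gives the 2-triflyloxy-1-alkene (enol triflate formation), the C3 carbonyl having no α-hydrogen and the tertiary C7–H and C16–H being kinetically inaccessible, so that no stereocentre is touched and the acetyl carbonyl is masked for the next steps.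

Step 6
Reactants: 8 1-[(1R,3aS,7aR)-5-methoxy-3a-methyl-4,7-dioxo-2,3,3a,4,7,7a-hexahydro-1H-inden-1-yl]ethenyl trifluoromethanesulfonate
Product: 9 1-[(1R,3aS,4S,7aR)-4-hydroxy-5-methoxy-3a-methyl-7-oxo-2,3,3a,4,7,7a-hexahydro-1H-inden-1-yl]ethenyl trifluoromethanesulfonate
Conditions: NaBH4, CeCl3·7H2O, MeOH/CH2Cl2, −78 °C
Reagents that add atoms: none
Why: Luche 1,2-reduction is chemoselective for the C3 enone carbonyl (the C15 carbonyl is a vinylogous ester and the alkenyl triflate is inert), and hydride is expected to enter from the α face anti to the pseudo-axial C4–C5 bond to give the 3β carbinol, whose configuration is deliberately left to be corrected by equilibration in step 12.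

Step 7
Reactants: 9 1-[(1R,3aS,4S,7aR)-4-hydroxy-5-methoxy-3a-methyl-7-oxo-2,3,3a,4,7,7a-hexahydro-1H-inden-1-yl]ethenyl trifluoromethanesulfonate
Product: 10 1-[(1R,3aS,4S,7aR)-4-hydroxy-6-iodo-5-methoxy-3a-methyl-7-oxo-2,3,3a,4,7,7a-hexahydro-1H-inden-1-yl]ethenyl trifluoromethanesulfonate
Conditions: I2 (1.5 equiv), pyridine, CH2Cl2, 0 → 25 °C
Reagents that add atoms: iodine, II
Why: Electrophilic α-iodination of the vinylogous ester at its nucleophilic carbon C1 (pyridine-mediated addition–elimination, Johnson-type α-iodination of an enone) installs the cross-coupling handle without affecting any stereocentre.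

Step 8
Reactants: 10 1-[(1R,3aS,4S,7aR)-4-hydroxy-6-iodo-5-methoxy-3a-methyl-7-oxo-2,3,3a,4,7,7a-hexahydro-1H-inden-1-yl]ethenyl trifluoromethanesulfonate, 11 (3S)-3,7-dimethylocta-1,6-diene ((S)-β-citronellene)
Product: 13 1-[(1R,3aS,4S,7aR)-6-[(3S)-3,7-dimethyloct-6-en-1-yl]-4-hydroxy-5-methoxy-3a-methyl-7-oxo-2,3,3a,4,7,7a-hexahydro-1H-inden-1-yl]ethenyl trifluoromethanesulfonate, via B-alkyl-9-BBN 12 (not isolated)
Conditions: 11, 9-BBN-H, THF, 0 → 25 °C; then 10, PdCl2(dppf) (5 mol %), AsPh3, Cs2CO3, DMF/H2O, 25 °C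
Reagents that add atoms: none
Why: 9-BBN hydroborates only the monosubstituted alkene of 11 in the anti-Markovnikov sense and the primary alkylborane undergoes B-alkyl Suzuki–Miyaura coupling with the α-iodoenone, whose C–I bond adds to zerovalent palladium far faster at 25 °C than the alkenyl triflate, so that the C1–C14 bond is formed and the C12 stereocentre is imported unchanged from 11.

Step 9
Reactants: 13 1-[(1R,3aS,4S,7aR)-6-[(3S)-3,7-dimethyloct-6-en-1-yl]-4-hydroxy-5-methoxy-3a-methyl-7-oxo-2,3,3a,4,7,7a-hexahydro-1H-inden-1-yl]ethenyl trifluoromethanesulfonate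
Product: 15 1-[(1R,3aS,4S,7aS)-6-[(3S)-3,7-dimethyloct-6-en-1-yl]-4-hydroxy-3a,7-dimethyl-5-oxo-2,3,3a,4,5,7a-hexahydro-1H-inden-1-yl]ethenyl trifluoromethanesulfonate, via methyl carbinol 14 (not isolated)
Conditions: MeMgBr (4 equiv), CeCl3 (4 equiv), THF, −78 °C; then 1 M HCl, THF, 0 °C
Reagents that add atoms: methylmagnesium bromide, C[Mg]Br; water, O
Why: Organocerium 1,2-addition to the vinylogous ester carbonyl (the alkenyl triflate survives at −78 °C) is followed by a Stork–Danheiser-type acid-triggered allylic transposition, in which ionisation of the tertiary carbinol of 14 gives a methoxy-stabilised allyl cation that water captures at C2, so that loss of methanol forms the new C2–O bond as the ketone together with the tetrasubstituted C1=C15 alkene and destroys the transient C15 stereocentre.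

Step 10
Reactants: 15 1-[(1R,3aS,4S,7aS)-6-[(3S)-3,7-dimethyloct-6-en-1-yl]-4-hydroxy-3a,7-dimethyl-5-oxo-2,3,3a,4,5,7a-hexahydro-1H-inden-1-yl]ethenyl trifluoromethanesulfonate
Product: 16 1-[(1R,3aS,4S,7aS)-4-hydroxy-3a,7-dimethyl-6-[(3R)-3-methyl-6-oxohexyl]-5-oxo-2,3,3a,4,5,7a-hexahydro-1H-inden-1-yl]ethenyl trifluoromethanesulfonate
Conditions: O3, CH2Cl2, −78 °C (Sudan Red 7B end point); PPh3
Reagents that add atoms: ozone, [O-][O+]=O
Why: Ozonolysis with reductive work-up cleaves only the electron-rich trisubstituted chain alkene (the conjugated tetrasubstituted enone and the alkenyl triflate are electron-poor) and unmasks the C9 aldehyde without periodate, which would cleave the α-ketol.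

Step 11
Reactants: 16 1-[(1R,3aS,4S,7aS)-4-hydroxy-3a,7-dimethyl-6-[(3R)-3-methyl-6-oxohexyl]-5-oxo-2,3,3a,4,5,7a-hexahydro-1H-inden-1-yl]ethenyl trifluoromethanesulfonate
Product: 18 (3S,4S,7R,9S,12R,16S)-9-acetoxy-3-hydroxytrinervita-1(15),8(19)-dien-2-one, via chromium-bound macrocyclic alkoxide 17 (not isolated)
Conditions: CrCl2 (15 mol %), (R)-N-[2-(4-isopropyl-4,5-dihydrooxazol-2-yl)-6-methylphenyl]methanesulfonamide (17 mol %), Et3N (17 mol %), NiCl2(dme) (2 mol %), Mn powder (2 equiv), LiCl (2 equiv), Ac2O (2.5 equiv), MeCN/THF, 25 °C, syringe pump (final 2 mM)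
Reagents that add atoms: acetic anhydride, CC(=O)OC(C)=O
Why: Proposed new method: an acylative, chromium-catalytic asymmetric Nozaki–Hiyama–Kishi macrocyclisation in which zerovalent nickel inserts into the alkenyl triflate, the alkenyl group passes to chromium carrying the chiral sulfonamide ligand and adds to the aldehyde on the face dictated by the ligand (closing the eleven-membered ring and setting C9 as S, the ligand enantiomer being chosen accordingly), and the resulting trivalent chromium alkoxide is released by O-acylation with acetic anhydride instead of the usual silylation, so that the C9 acetate C–O bond of the target is made in the turnover step while Mn returns chromium to the divalent state and the hindered C3–OH stays free, the closest known reactions being the Mn/TMSCl chromium-catalytic Nozaki–Hiyama–Kishi reaction and sulfonamide-ligand-controlled asymmetric Ni/Cr macrocyclisations.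

Step 12
Reactants: 18 (3S,4S,7R,9S,12R,16S)-9-acetoxy-3-hydroxytrinervita-1(15),8(19)-dien-2-one
Product: 20 (2R,3R,4S,7R,9S,12R,16S)-9-acetoxytrinervita-1(15),8(19)-diene-2,3-diol, via 3-epimerised ketol 19 (not isolated)
Conditions: DBU (0.3 equiv), CH2Cl2, 25 °C; then Me4NBH(OAc)3 (5 equiv), MeCN/AcOH, −20 °C
Reagents that add atoms: none
Why: Catalytic DBU equilibrates the α-ketol carbon C3 by enolisation to the 3α (equatorial) carbinol, because in the bridged tricycle the 3β-hydroxyl is 1,3-diaxial to the C16–C7 bond that must be pseudo-axial to carry the ansa bridge, and the Evans–Saksena reagent then binds this hydroxyl and delivers hydride intramolecularly to the same (α) face of the C2 ketone (hydroxyl-directed reduction), giving the 2β alcohol anti to O3, that is the trans-diol, without touching the acetate.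

**Compound list**
1 | 3-methoxy-5-methylphenol | COc1cc(C)cc(O)c1 | starting material
2 | 2-methoxy-6-methylcyclohexa-2,5-diene-1,4-dione | COC1=CC(=O)C=C(C)C1=O | intermediate
3 | 2-methylbuta-1,3-diene (isoprene) | C=CC(C)=C | starting material
4 | (4aR,8aS)-2-methoxy-6,8a-dimethyl-4a,5,8,8a-tetrahydronaphthalene-1,4-dione | O=C1[C@@H]2CC(C)=CC[C@]2(C)C(=O)C(OC)=C1 | intermediate
5 | (5R,6S)-2-methoxy-6-methyl-6-(2-oxoethyl)-5-(2-oxopropyl)cyclohex-2-ene-1,4-dione (keto-aldehyde, not isolated) | O=C1[C@H](CC(C)=O)[C@](C)(CC=O)C(=O)C(OC)=C1 | intermediate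
6 | (3aS,7aS)-3-acetyl-6-methoxy-7a-methyl-3a,7a-dihydro-1H-indene-4,7-dione | O=C1[C@@H]2C(C(C)=O)=CC[C@]2(C)C(=O)C(OC)=C1 | intermediate
7 | (3R,3aR,7aS)-3-acetyl-6-methoxy-7a-methyl-2,3,3a,7a-tetrahydro-1H-indene-4,7-dione | O=C1[C@@H]2[C@H](C(C)=O)CC[C@]2(C)C(=O)C(OC)=C1 | intermediate
8 | 1-[(1R,3aS,7aR)-5-methoxy-3a-methyl-4,7-dioxo-2,3,3a,4,7,7a-hexahydro-1H-inden-1-yl]ethenyl trifluoromethanesulfonate | O=C1[C@@H]2[C@H](C(=C)OS(=O)(=O)C(F)(F)F)CC[C@]2(C)C(=O)C(OC)=C1 | intermediate
9 | 1-[(1R,3aS,4S,7aR)-4-hydroxy-5-methoxy-3a-methyl-7-oxo-2,3,3a,4,7,7a-hexahydro-1H-inden-1-yl]ethenyl trifluoromethanesulfonate | O=C1[C@@H]2[C@H](C(=C)OS(=O)(=O)C(F)(F)F)CC[C@]2(C)[C@H](O)C(OC)=C1 | intermediate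
10 | 1-[(1R,3aS,4S,7aR)-4-hydroxy-6-iodo-5-methoxy-3a-methyl-7-oxo-2,3,3a,4,7,7a-hexahydro-1H-inden-1-yl]ethenyl trifluoromethanesulfonate | O=C1[C@@H]2[C@H](C(=C)OS(=O)(=O)C(F)(F)F)CC[C@]2(C)[C@H](O)C(OC)=C1I | intermediate
11 | (3S)-3,7-dimethylocta-1,6-diene ((S)-β-citronellene) | C=C[C@@H](C)CCC=C(C)C | starting material
12 | 9-[(3R)-3,7-dimethyloct-6-en-1-yl]-9-borabicyclo[3.3.1]nonane (not isolated) | CC(C)=CCC[C@H](C)CCB1C2CCCC1CCC2 | intermediate
13 | 1-[(1R,3aS,4S,7aR)-6-[(3S)-3,7-dimethyloct-6-en-1-yl]-4-hydroxy-5-methoxy-3a-methyl-7-oxo-2,3,3a,4,7,7a-hexahydro-1H-inden-1-yl]ethenyl trifluoromethanesulfonate | CC(C)=CCC[C@H](C)CCC=1C(=O)[C@@H]2[C@H](C(=C)OS(=O)(=O)C(F)(F)F)CC[C@]2(C)[C@H](O)C=1OC | intermediate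
14 | 1-[(1R,3aS,4S,7R,7aR)-6-[(3S)-3,7-dimethyloct-6-en-1-yl]-4,7-dihydroxy-5-methoxy-3a,7-dimethyl-2,3,3a,4,7,7a-hexahydro-1H-inden-1-yl]ethenyl trifluoromethanesulfonate (methyl carbinol, not isolated; C15 epimer drawn as expected, inconsequential) | CC(C)=CCC[C@H](C)CCC=1[C@](C)(O)[C@@H]2[C@H](C(=C)OS(=O)(=O)C(F)(F)F)CC[C@]2(C)[C@H](O)C=1OC | intermediate
15 | 1-[(1R,3aS,4S,7aS)-6-[(3S)-3,7-dimethyloct-6-en-1-yl]-4-hydroxy-3a,7-dimethyl-5-oxo-2,3,3a,4,5,7a-hexahydro-1H-inden-1-yl]ethenyl trifluoromethanesulfonate | CC(C)=CCC[C@H](C)CCC1=C(C)[C@@H]2[C@H](C(=C)OS(=O)(=O)C(F)(F)F)CC[C@]2(C)[C@H](O)C1=O | intermediate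
16 | 1-[(1R,3aS,4S,7aS)-4-hydroxy-3a,7-dimethyl-6-[(3R)-3-methyl-6-oxohexyl]-5-oxo-2,3,3a,4,5,7a-hexahydro-1H-inden-1-yl]ethenyl trifluoromethanesulfonate | O=CCC[C@H](C)CCC1=C(C)[C@@H]2[C@H](C(=C)OS(=O)(=O)C(F)(F)F)CC[C@]2(C)[C@H](O)C1=O | intermediate
17 | (3S,4S,7R,9S,12R,16S)-3,9-dihydroxytrinervita-1(15),8(19)-dien-2-one (formed as its chromium alkoxide, not isolated) | C=C1[C@@H](O)CC[C@H](C)CCC2=C(C)[C@@H]3[C@H]1CC[C@]3(C)[C@H](O)C2=O | intermediate
18 | (3S,4S,7R,9S,12R,16S)-9-acetoxy-3-hydroxytrinervita-1(15),8(19)-dien-2-one | C=C1[C@@H](OC(C)=O)CC[C@H](C)CCC2=C(C)[C@@H]3[C@H]1CC[C@]3(C)[C@H](O)C2=O | intermediate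
19 | (3R,4S,7R,9S,12R,16S)-9-acetoxy-3-hydroxytrinervita-1(15),8(19)-dien-2-one (not isolated) | C=C1[C@@H](OC(C)=O)CC[C@H](C)CCC2=C(C)[C@@H]3[C@H]1CC[C@]3(C)[C@@H](O)C2=O | intermediate
20 | (2R,3R,4S,7R,9S,12R,16S)-9-acetoxytrinervita-1(15),8(19)-diene-2,3-diol | C=C1[C@@H](OC(C)=O)CC[C@H](C)CCC2=C(C)[C@@H]3[C@H]1CC[C@]3(C)[C@@H](O)[C@@H]2O | target

**Step count and risks**

Total step count: 12. Longest linear sequence: 12 steps (1 → 20); compounds 3 and 11 are bought.

The three steps most likely to fail: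

Step 2 (enantio- and regiocontrol at the hindered, methyl-bearing quinone C=C). The fallback replaces the chiral Lewis acid by a covalent auxiliary and diastereomer separation. It sets out from 2: acid-catalysed exchange (TsOH, benzene, removal of methanol) of the methoxy group for (1R,2S,5R)-menthol gives 2-methyl-6-{[(1R,2S,5R)-5-methyl-2-(propan-2-yl)cyclohexyl]oxy}cyclohexa-2,5-diene-1,4-dione F1. SnCl4-chelated Diels–Alder reaction of F1 with 3 (CH2Cl2, −78 °C) gives the two diastereomeric adducts, from which (4aR,8aS)-6,8a-dimethyl-2-{[(1R,2S,5R)-5-methyl-2-(propan-2-yl)cyclohexyl]oxy}-4a,5,8,8a-tetrahydronaphthalene-1,4-dione F2 is separated by crystallisation or chromatography. TsOH in methanol exchanges the auxiliary for methoxy, and the fallback comes back to the route at 4.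

Step 11 (the proposed new step; nickel-mediated acylation of the alkenyl triflate, slow acyl transfer at chromium, or poor control at C9 could each defeat it). The fallback uses known chemistry only and sets out from 16: a stoichiometric Nozaki–Hiyama–Kishi macrocyclisation (CrCl2, catalytic NiCl2, DMSO, high dilution, no ligand, no anhydride) gives the free alcohol 17 and/or its C9 epimer (3S,4S,7R,9R,12R,16S)-3,9-dihydroxytrinervita-1(15),8(19)-dien-2-one F3, which are separated. Alcohol 17 is acetylated (Ac2O, pyridine, 0 °C), and F3 is esterified with inversion under Mitsunobu conditions (PPh3, DIAD, AcOH), the neopentyl C3–OH being inert in both cases. Both branches come back to the route at 18.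

Step 12 (the intramolecular hydride delivery must pass the axial C4 methyl group, and external attack would give the C2 epimer). The fallback sets out from 18: after the same DBU equilibration, Luche reduction (NaBH4, CeCl3·7H2O, MeOH, −78 °C) is expected to give the cis-diol (2S,3R,4S,7R,9S,12R,16S)-9-acetoxytrinervita-1(15),8(19)-diene-2,3-diol F4. Mitsunobu esterification of its allylic C2–OH with chloroacetic acid (PPh3, DIAD) inverts C2 and gives (2R,3R,4S,7R,9S,12R,16S)-9-acetoxy-3-hydroxytrinervita-1(15),8(19)-dien-2-yl chloroacetate F5. Thiourea/NaHCO3 in ethanol removes the chloroacetate in the presence of the acetate, and the fallback comes back to the route at 20.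

**Further compounds**
F1 | step 2 | 2-methyl-6-{[(1R,2S,5R)-5-methyl-2-(propan-2-yl)cyclohexyl]oxy}cyclohexa-2,5-diene-1,4-dione | CC1=CC(=O)C=C(O[C@@H]2C[C@H](C)CC[C@H]2C(C)C)C1=O
F2 | step 2 | (4aR,8aS)-6,8a-dimethyl-2-{[(1R,2S,5R)-5-methyl-2-(propan-2-yl)cyclohexyl]oxy}-4a,5,8,8a-tetrahydronaphthalene-1,4-dione | O=C1[C@@H]2CC(C)=CC[C@]2(C)C(=O)C(O[C@@H]3C[C@H](C)CC[C@H]3C(C)C)=C1
F3 | step 11 | (3S,4S,7R,9R,12R,16S)-3,9-dihydroxytrinervita-1(15),8(19)-dien-2-one | C=C1[C@H](O)CC[C@H](C)CCC2=C(C)[C@@H]3[C@H]1CC[C@]3(C)[C@H](O)C2=O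
F4 | step 12 | (2S,3R,4S,7R,9S,12R,16S)-9-acetoxytrinervita-1(15),8(19)-diene-2,3-diol | C=C1[C@@H](OC(C)=O)CC[C@H](C)CCC2=C(C)[C@@H]3[C@H]1CC[C@]3(C)[C@@H](O)[C@H]2O
F5 | step 12 | (2R,3R,4S,7R,9S,12R,16S)-9-acetoxy-3-hydroxytrinervita-1(15),8(19)-dien-2-yl chloroacetate | C=C1[C@@H](OC(C)=O)CC[C@H](C)CCC2=C(C)[C@@H]3[C@H]1CC[C@]3(C)[C@@H](O)[C@@H]2OC(=O)CCl
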